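Readings and results were computed for substances that don't exist; noise was put on by code.

- I decided to follow J as a share of the D charged, because three charges can then be compared directly.

| flask | D | Q | remark | time |
|---|---|---|---|---|
| amber | 0.22 M | 110 mM (held) | run made earlier |  |
| epsilon | 0.20 M | 110 mM (held) |  | 30 min |
| theta | 0.60 M | 110 mM (held) |  | 30 min |
| delta | 2.0 M | 110 mM (held) |  | 30 min |

amber run (percent of the D charged)

| time / min | J / % | D / % |
|---|---|---|
| 2.00 | 19.7 | 26.6 |
| 4.00 | 27.2 | 12.2 |
| 6.00 | 30.9 | 6.6 |
| 8.00 | 32.7 | 3.8 |
| 10.0 | 34.4 | 2.6 |

(each reading ± 0.5 percentage points)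

- at the start none of Q is in solution
- "hardly changes" means that all values lie within two and a half points (for a concentration: within two and a half percent of the largest)

1. [J] at the end for epsilon, theta, delta, in this order
2. how the row runs (rises, then falls / falls, then rises / hardly changes / rises all the way / falls all the way)

- I set up two extreme flasks. In the first, J keeps the share of 34.4 % last read in amber at any charge. In the second, extra D adds no J to amber's amount, so the share would be 12.6 % in theta and 3.78 % in delta.
- Amber pointed between them: J took 26.8 % of the D lost before 2.00 min, then 52.1 % up to 4.00 min. This selectivity, as read, rose as D fell, so I expected theta and delta to lose share early but still to pass through low D.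
- I wrote J's split of lost D as u/(u + D), where u is the even-split level, the D left, as a fraction of amber's charge, at which J and waste take equal shares.
- The second slice gave a first u of 21.1 %. Putting that back into the summed split over the slice gave 20.9 %, a reading that carries the scatter of 0.5 percentage points.
- As a check on the slice that u was not drawn from, u gave 19.5 % for amber at 2.00 min, against the 19.7 % read.
- I rescaled u to each charge as w, holding its concentration fixed, and for my reckoning set D to nil at 30 min, since amber held 2.6 % already at 10.0 min, sooner than that. The end share is then w times the log of one plus one over w: 38.5 % for epsilon, 20.2 % for theta and 8.71 % for delta. My share for delta stood between the extremes.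
- The forecast gave 0.078 M, 0.123 M and 0.176 M, each a little more than my shares come to, with the row rises all the way: “The yield falls but concentration still rises.”
- The flask gave 0.0755 M, 0.111 M and 0.139 M, and the row rises all the way.

    D + L ⇌ J (K = 390 M⁻¹, k = 0.0394 M⁻¹ s⁻¹)
    D → E (k = 1.30 × 10⁻⁴ s⁻¹)
    2 D → Z (k = 0.0333 M⁻¹ s⁻¹)
    2 L → X (k = 0.00192 M⁻¹ s⁻¹)
    Q ⇌ L, rate k5*(csat - [L]) (kL = 0.0525 s⁻¹)

- The share of J from u was 38.5 % in epsilon, where the flask gave 37.8 %, and 8.71 % in delta, where it gave 6.94 %. In delta, the first half-life of D at its charge by the pairing into Z, taken apart, was 7.51 s, shorter than the 13.2 s half-time of L's passage from Q, also taken apart, but in epsilon it was longer, at 75.1 s.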